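The spring flask is still moving.

| setting | spring | midnight | flask |
|---|---|---|---|
| starting material | 0.020 M | 0.010 M | 0.020 M |
| partner | 0.024 M | 0.024 M | 0.0240 M |
| temperature | 100 °C | 100 °C | 100 °C |
| remark | the very flask that is asked about, followed so far | run made earlier |  |
| time |  |  | 40 h |

| run | time / h | target / % | starting material / % |
|---|---|---|---|
| spring | 3.00 | 12.5 | 11.6 |
| spring | 6.00 | 20.1 | 5.8 |
| spring | 12.0 | 23.5 | 1.6 |
| spring | 20.0 | 23.5 | 1.3 |
| spring | 40.0 | 29.9 | 0.8 |
| midnight | 0.250 | 3.1 | 66.8 |
| midnight | 0.500 | 6.2 | 46.2 |
| midnight | 0.833 | 8.0 | 31.8 |
| midnight | 1.50 | 12.4 | 19.6 |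
| midnight | 3.00 | 15.2 | 15.1 |

(standard deviation of a reading: 1 percentage point)

- alder: at 40 h take out 90% of the target then present, then wait 3.0 d
- elm: at 40 h add partner, 100% of the amount charged, then wait 3.0 d
- ash: change nothing and wait 3.0 d more
- larch: at 40 h raise the temperature by 15 K, then wait 3.0 d

- removed target is counted in
- the earlier runs do not show what temperature does; that part of a forecast is a guess
- additions bring no volume worth counting

- target, in percent of the starting material first charged, at 40 h
- what to do for the largest gain in target; "none" if nothing gains more than 2 percentage points (alder / elm / ash / larch / none)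
- target present, with what was taken out counted in, in percent of the starting material first charged, after alder
- target present, with what was taken out counted in, in percent of the starting material first charged, after ash

For whoever takes over the spring flask at 40 h: it reads 29.9% target and 0.8% starting material, so 69.3% of the charge sits in an unread pool. That pool feeds the target, because from 12.0 h to 40.0 h the target readings rose by 6.4 percentage points, more than the 1.6% of starting material read at the first of those two times. The reckoning here takes an empty pool as the end state, so the pace is what counts, with the pool at 74.9% at the earlier reading: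

drain constant = ln(74.9% / 69.3%) / (40.0 h − 12.0 h) = 0.00278 h⁻¹

This drain constant, the pseudo-first-order fraction of the pool leaving per hour, is rough, since readings good to 1 point give a pool drop of 5.6 points.

ash: target = 29.9% + 69.3% × (1 − exp(−drain constant × 3.0 d)) = 29.9% + 13 points = 42.5%

Alder is reckoned at the same 42.5%, on the assumption that the drain ignores the target. If one partner goes into each target and the drain constant goes with free partner, which is an assumption here, elm multiplies both by 2.33, for a reckoned gain of 26 points, more than waiting. So add partner; larch is a guess.

The forecast gave 28% now, 32% after alder, 32% after ash, and chose ash: “Waiting is the safest gain”.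

The flask gives 28.9% now and 40.1% after either ash or alder, while larch gains 32 points, more than elm's 20 points, so the answer is larch. In the flask at 40.0 h, intermediate B holds 61.8%. The drain constant on intermediate A plus intermediate B, 66.0%, gives 12 points in 3.0 d, against 11 points in the flask.

    starting material ⇌ intermediate A (K = 3.00, k = 0.0250 min⁻¹, Ea = 117 kJ mol⁻¹, ΔH = −8.00 kJ mol⁻¹)
    intermediate A ⇌ intermediate B (K = 13.0, k = 0.00470 min⁻¹, Ea = 121 kJ mol⁻¹, ΔH = −40.0 kJ mol⁻¹)
    starting material + partner → target (k = 0.130 M⁻¹ min⁻¹, Ea = 66.0 kJ mol⁻¹)
    2 starting material → self-condensation product (k = 0.0380 M⁻¹ min⁻¹, Ea = 68.0 kJ mol⁻¹)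
    (constants at 100 °C)

For the neighbour with 0.096 M of partner, the reckoning assumes that the drain constant and the target-to-pool ratio of 0.314 read at 12.0 h are both multiplied by 4.00. Counting pool and target as the whole charge, it puts the neighbour's pool at 44.3% at that time and 32.5% at 40.0 h, and so its target at 67.5%; the computed neighbour holds 64.5%.

(The numbers in the tables are calculated for an exercise; the scatter is artificial.)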